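**Retrosynthetic overview** (prostanoid numbering: carboxyl carbon is C1, ring is C8–C12, ketone is C9, lower chain is C13–C20)

- The 15(S)-acetate with the 13(E)-alkene is the [3,3] isomer of a 13(S)-acetate with a 14(E)-alkene, so the last step is a suprafacial allylic acetate shift and the only stereocentre to be made is C13, directly on ring carbon C12.
- The single ring is closed once, from an acyclic allyl vinyl ether, in one pot: Claisen rearrangement (C10–C11), then rhodium hydroacylation (C9–C8). The C10=C11 unsaturation is added afterwards by Saegusa oxidation.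
- Enabling feature: in the cyclopentenone ring the ketone C9 is flanked by the unsubstituted C10–C11 unit and by the trans-vicinal pair C8/C12, which is the retron of a 4-pentenal O=C9–C10–C11–C12=C8. The oxygen on C13 is locked by allylic 1,3-strain against the alpha chain and directs hydride delivery to C12; C8 follows from syn addition.
- The acyclic precursor comes from three bought pieces: (E)-oct-2-enal plus ethynylmagnesium bromide (C11–C20), methyl 8-oxooctanoate (C1–C8, Nozaki–Hiyama–Kishi coupling) and butyl vinyl ether (C9–C10).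

Key step: step 7

Remark: methyl 8-oxooctanoate is taken as a catalogue compound.

**Step 1**
Reactants: 1 (E)-oct-2-enal; 2 ethynylmagnesium bromide
Product: 3 rac-(E)-dec-4-en-1-yn-3-ol
Conditions: THF, −78 → 0 °C; aq. NH4Cl
Reagents that add atoms: none
Why: 1,2-Addition of the alkynyl Grignard reagent to the aldehyde carbonyl of the enal (no copper, hence no conjugate addition) gives the propargylic, allylic alcohol as a racemate, the stereocentre being set in the next step.

**Step 2**
Reactants: 3 rac-(E)-dec-4-en-1-yn-3-ol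
Product: 4 (3S,4E)-dec-4-en-1-yn-3-ol
Conditions: Ti(OiPr)4 (10 mol %), L-(+)-diisopropyl tartrate (15 mol %), t-BuOOH (0.6 equiv), 4 Å molecular sieves, CH2Cl2, −20 °C
Reagents that add atoms: none
Why: Sharpless kinetic resolution by titanium–tartrate asymmetric epoxidation: with L-(+)-diisopropyl tartrate the (3R) alcohol should be epoxidised fast at its (E)-alkene to the erythro epoxy alcohol, while the (3S) alcohol, whose ethynyl group occupies the position that the carbinol hydrogen takes in the fast-reacting enantiomer, should be left in high enantiomeric purity, which sets the one stereocentre (C13) from which all others are relayed.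

**Step 3**
Reactants: 4 (3S,4E)-dec-4-en-1-yn-3-ol
Product: 5 tert-butyl{[(3S,4E)-dec-4-en-1-yn-3-yl]oxy}dimethylsilane
Conditions: t-BuMe2SiCl, imidazole, DMF, 25 °C
Reagents that add atoms: tert-butyldimethylsilyl chloride, CC(C)(C)[Si](C)(C)Cl
Why: Imidazole-mediated silylation of the secondary alcohol with retention; the bulky, non-coordinating silyl ether is chosen to shield one alkene face in step 7 and to survive organochromium, amide base and rhodium.

**Step 4**
Reactants: 5 tert-butyl{[(3S,4E)-dec-4-en-1-yn-3-yl]oxy}dimethylsilane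
Product: 7 tert-butyl{[(3S,4E)-2-iododeca-1,4-dien-3-yl]oxy}dimethylsilane, via alkenylstannane 6 (not isolated)
Conditions: Bu3SnH, Mo(CO)3(CNtBu)3 (2 mol %), hydroquinone, THF, 55 °C; then I2, CH2Cl2, 0 °C
Reagents that add atoms: iodine, II
Why: Molybdenum-catalysed hydrostannation of O-protected propargylic alcohols places tin on the internal alkyne carbon, and iododestannylation (ipso substitution at tin) then gives the 2-iodo-1-alkene without touching the (E)-alkene or the stereocentre.

**Step 5**
Reactants: 7 tert-butyl{[(3S,4E)-2-iododeca-1,4-dien-3-yl]oxy}dimethylsilane; 8 methyl 8-oxooctanoate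
Product: 9 methyl (10S,11E)-10-[(tert-butyldimethylsilyl)oxy]-8-hydroxy-9-methylideneheptadec-11-enoate (both C8 epimers)
Conditions: CrCl2 (4 equiv), NiCl2 (1 mol %), DMF, 25 °C
Reagents that add atoms: none
Why: Nozaki–Hiyama–Kishi coupling: the alkenylchromium species adds to the aldehyde and ignores the methyl ester; the new carbinol centre (C8) is formed as a mixture of epimers, which is harmless because it becomes sp2 in step 7.

**Step 6**
Reactants: 9 methyl (10S,11E)-10-[(tert-butyldimethylsilyl)oxy]-8-hydroxy-9-methylideneheptadec-11-enoate; 10 butyl vinyl ether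
Product: 11 methyl (10S,11E)-10-[(tert-butyldimethylsilyl)oxy]-8-(ethenyloxy)-9-methylideneheptadec-11-enoate (both C8 epimers)
Conditions: Pd(OCOCF3)2 (5 mol %), 4,7-diphenyl-1,10-phenanthroline, Et3N, butyl vinyl ether (solvent), 75 °C
Reagents that add atoms: none
Why: Palladium-catalysed transfer vinylation (transetherification) from butyl vinyl ether, used in excess, converts the allylic alcohol into the allyl vinyl ether needed for the Claisen rearrangement.

**Step 7**
Reactants: 11 methyl (10S,11E)-10-[(tert-butyldimethylsilyl)oxy]-8-(ethenyloxy)-9-methylideneheptadec-11-enoate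
Product: 13 methyl 7-[(1R,2S)-2-[(1S,2E)-1-[(tert-butyldimethylsilyl)oxy]oct-2-en-1-yl]-5-oxocyclopentyl]heptanoate, via Claisen aldehyde 12 (not isolated)
Conditions: acetone, 130 °C (sealed tube); then 25 °C, [Rh(nbd)(Ph2PCH2CH2PPh2)]BF4 (10 mol %, activated with H2), 25 → 50 °C
Reagents that add atoms: none
Why: Heating 11 triggers an aliphatic Claisen rearrangement through a chair transition state with the C8 chain equatorial, which forms C10–C11 and unmasks the 4-enal 12 with the (8Z) trisubstituted C8=C12 alkene (alpha chain cis to the C13 branch); cationic monovalent rhodium then adds oxidatively to the aldehyde C9–H bond, the hydride migrates to C12 to give a six-membered acyl rhodacycle, and C–C reductive elimination forms C9–C8. The closest known reaction type is the one-pot Claisen rearrangement/rhodium-catalysed intramolecular hydroacylation of allyl vinyl ethers to cyclopentanones, together with the [Rh(diphosphine)]+ cyclisation of 4-pentenals. The cyclopentanone, the only ring closed, forms by a formal 5-endo hydroacylation of the C8=C12 alkene by way of the six-membered rhodacycle. C8 is set by syn addition of acyl and hydrogen across the (Z) alkene, which places the two chains trans (and C8, alpha to the ketone, can still equilibrate to trans); C12 is set by the C13 stereocentre, because allylic 1,3-strain with the cis alpha chain holds C13–H in the alkene plane so that the silyloxy group covers one face while the C14=C15 alkene lies on the other and can chelate rhodium, and hydride delivery anti to the silyloxy group gives (12S). The step needs face selectivity at C12, secured by this locked conformation, chemoselectivity for the C8=C12 alkene over C14=C15, secured by the preference for the six-membered rhodacycle, and cyclisation over decarbonylation, secured by running the cationic catalyst near room temperature.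

**Step 8**
Reactants: 13 methyl 7-[(1R,2S)-2-[(1S,2E)-1-[(tert-butyldimethylsilyl)oxy]oct-2-en-1-yl]-5-oxocyclopentyl]heptanoate
Product: 15 methyl 7-[(1R,2S)-2-[(1S,2E)-1-[(tert-butyldimethylsilyl)oxy]oct-2-en-1-yl]-5-oxocyclopent-3-en-1-yl]heptanoate, via trimethylsilyl enol ether 14 (not isolated)
Conditions: LiN(iPr)2 (1.1 equiv), Me3SiCl, THF, −78 °C; then Pd(OAc)2 (1 equiv), MeCN, 25 °C
Reagents that add atoms: none
Why: Saegusa–Ito oxidation: LiN(iPr)2 deprotonates the ketone kinetically at the unsubstituted C10 methylene (not at the tertiary C8, and faster than the ester), and Pd(OAc)2 converts the silyl enol ether into the C10=C11 enone by beta-hydride elimination, leaving C8 and C12 untouched.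

**Step 9**
Reactants: 15 methyl 7-[(1R,2S)-2-[(1S,2E)-1-[(tert-butyldimethylsilyl)oxy]oct-2-en-1-yl]-5-oxocyclopent-3-en-1-yl]heptanoate
Product: 16 methyl 7-[(1R,2S)-2-[(1S,2E)-1-hydroxyoct-2-en-1-yl]-5-oxocyclopent-3-en-1-yl]heptanoate
Conditions: HF·pyridine, pyridine, THF, 0 → 25 °C
Reagents that add atoms: none
Why: Acidic fluoride cleavage of the secondary silyl ether; base is avoided because the gamma-hydrogen at C12 of the 4-substituted cyclopentenone is prone to base-induced double-bond migration.

**Step 10**
Reactants: 16 methyl 7-[(1R,2S)-2-[(1S,2E)-1-hydroxyoct-2-en-1-yl]-5-oxocyclopent-3-en-1-yl]heptanoate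
Product: 17 7-[(1R,2S)-2-[(1S,2E)-1-hydroxyoct-2-en-1-yl]-5-oxocyclopent-3-en-1-yl]heptanoic acid
Conditions: pig liver esterase, phosphate buffer pH 7.5, acetone (10 %), 30 °C
Reagents that add atoms: water, O
Why: Carboxylesterase-catalysed hydrolysis at neutral pH, the usual mild saponification of prostaglandin methyl esters, frees the acid without hydroxide and before any acetate is present that the enzyme could also cleave.

**Step 11**
Reactants: 17 7-[(1R,2S)-2-[(1S,2E)-1-hydroxyoct-2-en-1-yl]-5-oxocyclopent-3-en-1-yl]heptanoic acid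
Product: 19 7-[(1R,2S)-2-[(1S,2E)-1-(acetyloxy)oct-2-en-1-yl]-5-oxocyclopent-3-en-1-yl]heptanoic acid, via mixed anhydride 18 (not isolated)
Conditions: Ac2O, pyridine, DMAP (cat.), CH2Cl2, 0 °C; then H2O, THF, 25 °C
Reagents that add atoms: acetic anhydride, CC(=O)OC(C)=O
Why: DMAP-catalysed O-acetylation with retention at C13; the carboxylic acid is carried through as its mixed anhydride, which water hydrolyses back in the second stage.

**Step 12**
Reactants: 19 7-[(1R,2S)-2-[(1S,2E)-1-(acetyloxy)oct-2-en-1-yl]-5-oxocyclopent-3-en-1-yl]heptanoic acid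
Product: 20 7-[(1R,2S)-2-[(1E,3S)-3-(acetyloxy)oct-1-en-1-yl]-5-oxocyclopent-3-en-1-yl]heptanoic acid (the target)
Conditions: PdCl2(MeCN)2 (10 mol %), THF, 25 °C
Reagents that add atoms: none
Why: The divalent-palladium-catalysed [3,3]-sigmatropic rearrangement of the allylic acetate (cyclisation-induced, via a six-membered acetoxonium ring with the cyclopentenyl group equatorial) is suprafacial, so the (13S) acetate with the (14E) alkene should give the (15S) acetate with the (13E) alkene, and the equilibrium should favour the acetate on the less hindered C15.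

**Compound list**

1 | (E)-oct-2-enal | CCCCC/C=C/C=O | starting material
2 | ethynylmagnesium bromide | C#C[Mg]Br | starting material
3 | rac-(E)-dec-4-en-1-yn-3-ol | C#CC(O)/C=C/CCCCC | intermediate
4 | (3S,4E)-dec-4-en-1-yn-3-ol | C#C[C@@H](O)/C=C/CCCCC | intermediate
5 | tert-butyl{[(3S,4E)-dec-4-en-1-yn-3-yl]oxy}dimethylsilane | C#C[C@@H](O[Si](C)(C)C(C)(C)C)/C=C/CCCCC | intermediate
6 | tributyl{(3S,4E)-3-[(tert-butyldimethylsilyl)oxy]deca-1,4-dien-2-yl}stannane | C=C([Sn](CCCC)(CCCC)CCCC)[C@@H](O[Si](C)(C)C(C)(C)C)/C=C/CCCCC | intermediate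
7 | tert-butyl{[(3S,4E)-2-iododeca-1,4-dien-3-yl]oxy}dimethylsilane | C=C(I)[C@@H](O[Si](C)(C)C(C)(C)C)/C=C/CCCCC | intermediate
8 | methyl 8-oxooctanoate | O=CCCCCCCC(=O)OC | starting material
9 | methyl (10S,11E)-10-[(tert-butyldimethylsilyl)oxy]-8-hydroxy-9-methylideneheptadec-11-enoate (both C8 epimers) | C=C(C(O)CCCCCCC(=O)OC)[C@@H](O[Si](C)(C)C(C)(C)C)/C=C/CCCCC | intermediate
10 | butyl vinyl ether | C=COCCCC | starting material
11 | methyl (10S,11E)-10-[(tert-butyldimethylsilyl)oxy]-8-(ethenyloxy)-9-methylideneheptadec-11-enoate (both C8 epimers) | C=COC(CCCCCCC(=O)OC)C(=C)[C@@H](O[Si](C)(C)C(C)(C)C)/C=C/CCCCC | intermediate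
12 | methyl (8Z)-9-[(1S,2E)-1-[(tert-butyldimethylsilyl)oxy]oct-2-en-1-yl]-12-oxododec-8-enoate | O=CCC/C(=C/CCCCCCC(=O)OC)[C@@H](O[Si](C)(C)C(C)(C)C)/C=C/CCCCC | intermediate
13 | methyl 7-[(1R,2S)-2-[(1S,2E)-1-[(tert-butyldimethylsilyl)oxy]oct-2-en-1-yl]-5-oxocyclopentyl]heptanoate | CCCCC/C=C/[C@H](O[Si](C)(C)C(C)(C)C)[C@H]1CCC(=O)[C@@H]1CCCCCCC(=O)OC | intermediate
14 | methyl 7-[(1R,2S)-2-[(1S,2E)-1-[(tert-butyldimethylsilyl)oxy]oct-2-en-1-yl]-5-[(trimethylsilyl)oxy]cyclopent-4-en-1-yl]heptanoate | CCCCC/C=C/[C@H](O[Si](C)(C)C(C)(C)C)[C@H]1CC=C(O[Si](C)(C)C)[C@@H]1CCCCCCC(=O)OC | intermediate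
15 | methyl 7-[(1R,2S)-2-[(1S,2E)-1-[(tert-butyldimethylsilyl)oxy]oct-2-en-1-yl]-5-oxocyclopent-3-en-1-yl]heptanoate | CCCCC/C=C/[C@H](O[Si](C)(C)C(C)(C)C)[C@H]1C=CC(=O)[C@@H]1CCCCCCC(=O)OC | intermediate
16 | methyl 7-[(1R,2S)-2-[(1S,2E)-1-hydroxyoct-2-en-1-yl]-5-oxocyclopent-3-en-1-yl]heptanoate | CCCCC/C=C/[C@H](O)[C@H]1C=CC(=O)[C@@H]1CCCCCCC(=O)OC | intermediate
17 | 7-[(1R,2S)-2-[(1S,2E)-1-hydroxyoct-2-en-1-yl]-5-oxocyclopent-3-en-1-yl]heptanoic acid | CCCCC/C=C/[C@H](O)[C@H]1C=CC(=O)[C@@H]1CCCCCCC(=O)O | intermediate
18 | acetic 7-[(1R,2S)-2-[(1S,2E)-1-(acetyloxy)oct-2-en-1-yl]-5-oxocyclopent-3-en-1-yl]heptanoic anhydride | CCCCC/C=C/[C@H](OC(C)=O)[C@H]1C=CC(=O)[C@@H]1CCCCCCC(=O)OC(C)=O | intermediate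
19 | 7-[(1R,2S)-2-[(1S,2E)-1-(acetyloxy)oct-2-en-1-yl]-5-oxocyclopent-3-en-1-yl]heptanoic acid | CCCCC/C=C/[C@H](OC(C)=O)[C@H]1C=CC(=O)[C@@H]1CCCCCCC(=O)O | intermediate
20 | 7-[(1R,2S)-2-[(1E,3S)-3-(acetyloxy)oct-1-en-1-yl]-5-oxocyclopent-3-en-1-yl]heptanoic acid | CCCCC[C@@H](/C=C/[C@H]1C=CC(=O)[C@@H]1CCCCCCC(=O)O)OC(C)=O | target

**Step count and risks**

Total step count: 12. Longest linear sequence: 12 steps (1 → 20).

Steps most likely to fail:

1. Step 7. The hydride may be delivered to C12 with poor facial selectivity, and insertion of the trisubstituted alkene may be slow enough for decarbonylation or alkene migration to compete. Fallback, from 11 back to 13: the one-pot is given up and control is moved from the substrate to the reagent. Compound 11 is rearranged alone (acetone, 130 °C), aldehyde 12 is isolated and freed from the minor alkene isomer by chromatography, and the ring is closed by asymmetric intramolecular hydroacylation with a chiral cationic rhodium–bisphosphine catalyst, [Rh((S)-BINAP)]ClO4 or its (R) antipode, whichever is matched with the C13 centre, to give 13. This fallback makes no compound outside the list (F0).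

2. Step 6. Vinyl transfer to the hindered secondary allylic alcohol may stay incomplete, and the vinyl ether may be lost by acid-induced cleavage on isolation. Fallback, from 9 back to 11: an acetal-elimination route. Compound 9 is treated with ethyl vinyl ether and pyridinium p-toluenesulfonate to give the mixed acetal methyl (10S,11E)-10-[(tert-butyldimethylsilyl)oxy]-8-(1-ethoxyethoxy)-9-methylideneheptadec-11-enoate F1. Me3SiOTf and Et3N in CH2Cl2 at 0 °C then eliminate ethoxytrimethylsilane from F1 to give 11.

3. Step 4. Tin may be delivered to the terminal instead of the internal alkyne carbon next to the bulky silyloxy branch, and the alkenylstannane may be protodestannylated. Fallback, from 5 back to 7: haloboration instead of hydrometalation. B-iodo-9-borabicyclo[3.3.1]nonane adds syn across the terminal alkyne of 5 (pentane, −20 °C) with iodine on the internal carbon, giving the alkenylborane 9-[(1Z,3S,4E)-3-[(tert-butyldimethylsilyl)oxy]-2-iododeca-1,4-dien-1-yl]-9-borabicyclo[3.3.1]nonane F2. Protonolysis of the C–B bond of F2 with acetic acid gives 7.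

**Further compounds**

F0 | step 7 | none | none
F1 | step 6 | methyl (10S,11E)-10-[(tert-butyldimethylsilyl)oxy]-8-(1-ethoxyethoxy)-9-methylideneheptadec-11-enoate | CCOC(C)OC(CCCCCCC(=O)OC)C(=C)[C@@H](O[Si](C)(C)C(C)(C)C)/C=C/CCCCC
F2 | step 4 | 9-[(1Z,3S,4E)-3-[(tert-butyldimethylsilyl)oxy]-2-iododeca-1,4-dien-1-yl]-9-borabicyclo[3.3.1]nonane | I/C(=C\B1C2CCCC1CCC2)[C@@H](O[Si](C)(C)C(C)(C)C)/C=C/CCCCC
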